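**Plan**

- Retrosynthesis: the C3 configuration, the acetate and the free C15 alcohol are adjusted last, and C6 is deoxygenated through the xanthate of hydroxy acid 17. Ring B is then cut at C6–C7 and C9–C10 in one step back to the bis-allylic ether acid 14, and C5–C6 is cut (Stille) to ring A triflate 7 and stannane 12.
- Enabling feature: C7–C8(=C17)–C9 of ring B is a 2-methylidenepropane-1,3-diyl unit whose C9 arm carries C11–C16, which is the prenyl end of geraniol, and C10–C5–C6 of ring A is a β-methyl enal equivalent. Tying C6 to C9 through a temporary ether oxygen lets a [2,3] shift, a [3,3] shift and a carbonyl-ene closure run in sequence.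
- Forward order: ring A (from methyl 2,6-dimethoxybenzoate) and the chain (from geraniol) are made separately and joined at C5–C6; ring B closes in step 12; the helpers (the C6 oxygen and the free C19 acid) are removed or returned to the methyl ester in steps 13 and 14.
- Stereochemistry: C4 from the CBS desymmetrisation; the C9–O carbinol from Shi epoxidation, relayed to C9 and C10 by the two sigmatropic shifts; C5 by enolate protonation; C3 by LiBH(s-Bu)3 reduction of the 3-ketone; the C13 alkene from geraniol.

Key step: step 12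

Remark: labdane numbering is used (ring A = C1–C5, C10; ring B = C5–C10; C17 = exocyclic CH2; C18 and C19 = methyl and ester carbon on C4; C20 = methyl on C10; C11–C16 = side chain).
Remark: the hydride in step 2 is assumed to enter anti to the axial ester (cis-hydroxy ester). If it enters syn, the enantiomeric catalyst gives the same C4 configuration, and C3 is reset in steps 16 and 17 in either case.
Remark: tributyl(iodomethyl)stannane is taken as a commercial reagent.
Remark: the 6-hydroxyl of 17 is written as 6β (axial), as the ene transition state requires. Its configuration is of no consequence because C6 becomes CH2 in step 14. Compound 17 is carried into step 13 as the crude acid after a cold work-up, since strong acid or heat would close the 6β-hydroxyl onto C19.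

**Route**

Step 1
Reactants: 1 methyl 2,6-dimethoxybenzoate
Product: 3 methyl 1-methyl-2,6-dioxocyclohexane-1-carboxylate, via bis-enol ether 2 (not isolated)
Conditions: Li, NH3(l), THF, t-BuOH (1 equiv), −78 °C; MeI; then 1 M HCl, THF, rt
Reagents that add atoms: iodomethane, CI; water, O
Why: Birch reductive alkylation of the benzoate should give the 1-methyl-2,5-diene ester, whose two enol ethers hydrolyse in dilute acid to the prochiral 2,2-disubstituted 1,3-dione (no stereocentre yet).

Step 2
Reactants: 3 methyl 1-methyl-2,6-dioxocyclohexane-1-carboxylate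
Product: 4 methyl (1S,2S)-2-hydroxy-1-methyl-6-oxocyclohexane-1-carboxylate
Conditions: (R)-2-methyl-CBS-oxazaborolidine (cat.), BH3·SMe2 (0.6 equiv), THF, −40 °C; MeOH
Reagents that add atoms: none
Why: Corey–Bakshi–Shibata reduction should desymmetrise the dione, the catalyst fixing the (S)-carbinol and hydride delivery anti to the axial ester selecting the carbonyl that leaves the quaternary carbon (C4 of the target) correctly configured, while the carbinol is only a placeholder.

Step 3
Reactants: 4 methyl (1S,2S)-2-hydroxy-1-methyl-6-oxocyclohexane-1-carboxylate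
Product: 5 methyl (1S,2S)-2-(tert-butyldimethylsilyloxy)-1-methyl-6-oxocyclohexane-1-carboxylate
Conditions: TBSOTf, 2,6-lutidine, CH2Cl2, 0 °C
Reagents that add atoms: tert-butyldimethylsilyl trifluoromethanesulfonate, CC(C)(C)[Si](C)(C)OS(=O)(=O)C(F)(F)F
Why: O-silylation with the silyl triflate is the standard protection for a hindered secondary alcohol next to a quaternary carbon and leaves both stereocentres untouched.

Step 4
Reactants: 5 methyl (1S,2S)-2-(tert-butyldimethylsilyloxy)-1-methyl-6-oxocyclohexane-1-carboxylate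
Product: 6 methyl (1S,2S)-2-(tert-butyldimethylsilyloxy)-1,5-dimethyl-6-oxocyclohexane-1-carboxylate (C5 epimers)
Conditions: LiN(i-Pr)2, THF, −78 °C; MeI, −78 → 0 °C
Reagents that add atoms: iodomethane, CI
Why: enolate alkylation can occur only on the CH2 side of the ketone (the other α-carbon is quaternary) and brings in C20; the new centre is irrelevant because it becomes sp2 in step 5.

Step 5
Reactants: 6 methyl (1S,2S)-2-(tert-butyldimethylsilyloxy)-1,5-dimethyl-6-oxocyclohexane-1-carboxylate
Product: 7 methyl (1S,6S)-6-(tert-butyldimethylsilyloxy)-1,3-dimethyl-2-(trifluoromethylsulfonyloxy)cyclohex-2-ene-1-carboxylate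
Conditions: KN(SiMe3)2, THF, −78 → 0 °C; PhNTf2
Reagents that add atoms: N-phenylbis(trifluoromethanesulfonimide), O=S(=O)(N(c1ccccc1)S(=O)(=O)C(F)(F)F)C(F)(F)F
Why: enol triflate formation is regiospecific because only one α-hydrogen remains, so the tetrasubstituted C5=C10 alkene of ring A results.

Step 6
Reactants: 8 geraniol
Product: 9 tert-butyl[(2E)-3,7-dimethylocta-2,6-dienyloxy]dimethylsilane
Conditions: TBSCl, imidazole, CH2Cl2, rt
Reagents that add atoms: tert-butyldimethylsilyl chloride, CC(C)(C)[Si](C)(C)Cl
Why: routine silylation of a primary allylic alcohol gives an ether that tolerates the basic, Lewis acidic and radical steps that follow.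

Step 7
Reactants: 9 tert-butyl[(2E)-3,7-dimethylocta-2,6-dienyloxy]dimethylsilane
Product: 10 tert-butyl{[(2E)-5-[(2R)-3,3-dimethyloxiran-2-yl]-3-methylpent-2-enyl]oxy}dimethylsilane
Conditions: D-fructose-derived Shi ketone (cat.), Oxone (KHSO5), K2CO3, Bu4NHSO4 (cat.), MeCN/CH2(OMe)2/aqueous buffer, 0 °C
Reagents that add atoms: potassium peroxymonosulfate, [K+].[O-]S(=O)(=O)OO
Why: Shi asymmetric epoxidation should take the more electron-rich terminal alkene (the other is deactivated by the allylic silyloxy group) through the spiro transition state, setting the (R)-epoxide carbon that becomes the C9–O carbinol.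

Step 8
Reactants: 10 tert-butyl{[(2E)-5-[(2R)-3,3-dimethyloxiran-2-yl]-3-methylpent-2-enyl]oxy}dimethylsilane
Product: 11 (3R,6E)-8-(tert-butyldimethylsilyloxy)-2,6-dimethylocta-1,6-dien-3-ol
Conditions: Et2AlCl, lithium 2,2,6,6-tetramethylpiperidide (LiNC9H18), toluene, 0 °C
Reagents that add atoms: none
Why: the aluminium amide isomerises the trisubstituted epoxide to the allylic alcohol by removing a methyl proton while the tertiary C–O bond breaks, so the secondary C–O bond and its (R) configuration are retained.

Step 9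
Reactants: 11 (3R,6E)-8-(tert-butyldimethylsilyloxy)-2,6-dimethylocta-1,6-dien-3-ol
Product: 12 tributyl({[(3R,6E)-8-(tert-butyldimethylsilyloxy)-2,6-dimethylocta-1,6-dien-3-yl]oxy}methyl)stannane
Conditions: KH, THF, 0 °C; Bu3SnCH2I, rt
Reagents that add atoms: tributyl(iodomethyl)stannane, CCCC[Sn](CCCC)(CCCC)CI
Why: Williamson etherification of the potassium alkoxide with the primary iodide brings in C6 as an alkoxymethylstannane without touching the carbinol centre.

Step 10
Reactants: 7 methyl (1S,6S)-6-(tert-butyldimethylsilyloxy)-1,3-dimethyl-2-(trifluoromethylsulfonyloxy)cyclohex-2-ene-1-carboxylate; 12 tributyl({[(3R,6E)-8-(tert-butyldimethylsilyloxy)-2,6-dimethylocta-1,6-dien-3-yl]oxy}methyl)stannane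
Product: 13 methyl (1R,6S)-6-(tert-butyldimethylsilyloxy)-2-({[(3R,6E)-8-(tert-butyldimethylsilyloxy)-2,6-dimethylocta-1,6-dien-3-yl]oxy}methyl)-1,3-dimethylcyclohex-2-ene-1-carboxylate
Conditions: Pd(PPh3)4 (zerovalent palladium, cat.), LiCl, CuI (cat.), 1,4-dioxane, 90 °C
Reagents that add atoms: none
Why: Stille coupling of an alkenyl triflate with an alkoxymethylstannane forms C5–C6 and gives the bis-allylic ether in which C6 and C9 are tied through oxygen, with no stereocentre involved.

Step 11
Reactants: 13 methyl (1R,6S)-6-(tert-butyldimethylsilyloxy)-2-({[(3R,6E)-8-(tert-butyldimethylsilyloxy)-2,6-dimethylocta-1,6-dien-3-yl]oxy}methyl)-1,3-dimethylcyclohex-2-ene-1-carboxylate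
Product: 14 (1R,6S)-6-(tert-butyldimethylsilyloxy)-2-({[(3R,6E)-8-(tert-butyldimethylsilyloxy)-2,6-dimethylocta-1,6-dien-3-yl]oxy}methyl)-1,3-dimethylcyclohex-2-ene-1-carboxylic acid
Conditions: NaSEt, DMF, 60 °C; 1 M HCl work-up
Reagents that add atoms: none
Why: SN2 demethylation by thiolate at the ester methyl group cleaves this neopentyl-type ester where acyl attack would fail, and the free acid is needed so that the alkoxide of step 12 cannot lactonise onto C19.

Step 12
Reactants: 14 (1R,6S)-6-(tert-butyldimethylsilyloxy)-2-({[(3R,6E)-8-(tert-butyldimethylsilyloxy)-2,6-dimethylocta-1,6-dien-3-yl]oxy}methyl)-1,3-dimethylcyclohex-2-ene-1-carboxylic acid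
Product: 17 3β,15-bis(tert-butyldimethylsilyloxy)-6β-hydroxylabda-8(17),13E-dien-19-oic acid, via dienol acid 15 (not isolated), via aldehyde acid 16 (not isolated)
Conditions: KH (3.5 equiv), 18-crown-6, THF, 0 → 25 °C; MeOH (3 equiv), −78 °C; Me2AlCl (6 equiv), CH2Cl2, −78 → −20 °C; cold 0.5 M HCl work-up, 0 °C
Reagents that add atoms: none
Why: KH first forms the carboxylate, which should guide removal of a C6–H next to the ether oxygen, and the carbanion undergoes a suprafacial [2,3]-Wittig shift through an envelope transition state (ring A residue exo, side chain pseudo-equatorial) that makes C6–C7, gives the (E)-C8=C9 alkene and relays the (R)-carbinol centre of the C9–O bond to the (S)-alkoxide of 15; this alkoxide then rearranges by a chair anionic oxy-Cope [3,3] shift that makes C9–C10 on the α-face of ring A (C6–O⁻ pseudo-equatorial, anti to the axial C19 carboxylate), breaks C6–C7 again and sets C9 and C10 together, with C20 pushed to the β-face. MeOH protonates the aldehyde enolate at C5 from the α-face, anti to the axial C19 and C20 groups, giving 16 with the trans relationship needed for ring B. Me2AlCl then closes ring B by a type 2 carbonyl-ene reaction (six-membered chair transition state, exo with respect to the C6 carbonyl and endo with respect to the C7=C8 alkene) that re-forms C6–C7, moves the double bond to C8=C17 and gives the aluminium salt of 17, whose 6β-hydroxyl is axial because the hydrogen passes from the C17 methyl group to oxygen on that face, and the brief cold acid work-up releases the hydroxy acid without closing it onto C19. The closest known reaction types are the tandem [2,3]-Wittig–anionic oxy-Cope rearrangement of bis-allylic ethers and the Me2AlCl-promoted type 2 ene cyclisation of 5-methylhex-5-enals to 3-methylidenecyclohexanols; together they amount to a [3+3] annulation in which the isopropenyl carbinol acts as a 2-methylidenepropane-1,3-diyl synthon. The step needs deprotonation at C6 and not at C9–H, (E) geometry in the first shift and α-face selectivity in the second; the primary, carboxylate-flanked CH2 group, the 2-methyl group of the migrating allyl unit (which disfavours the endo arrangement) and the matched shielding of the β-face by the axial carboxylate are expected to secure these.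

Step 13
Reactants: 17 3β,15-bis(tert-butyldimethylsilyloxy)-6β-hydroxylabda-8(17),13E-dien-19-oic acid
Product: 18 methyl 3β,15-bis(tert-butyldimethylsilyloxy)-6β-[(methylsulfanyl)carbonothioyloxy]labda-8(17),13E-dien-19-oate
Conditions: NaH (3 equiv), imidazole (cat.), THF/DMF, 0 °C → rt; CS2; MeI (excess), rt
Reagents that add atoms: carbon disulfide, S=C=S; iodomethane, CI
Why: the sodium alkoxide–carboxylate of 17 adds through its alkoxide to CS2 before any electrophile is present, and excess MeI then S-methylates the dithiocarbonate and O-methylates the carboxylate in the same flask (xanthate formation for a Barton–McCombie deoxygenation combined with carboxylate alkylation), so that no free alkoxide remains to close onto the new methyl ester.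

Step 14
Reactants: 18 methyl 3β,15-bis(tert-butyldimethylsilyloxy)-6β-[(methylsulfanyl)carbonothioyloxy]labda-8(17),13E-dien-19-oate
Product: 19 methyl 3β,15-bis(tert-butyldimethylsilyloxy)labda-8(17),13E-dien-19-oate
Conditions: Bu3SnH, AIBN (cat.), toluene, 110 °C
Reagents that add atoms: none
Why: Barton–McCombie deoxygenation removes the helper oxygen at C6 through a secondary radical that is reduced by the tin hydride, leaving the alkenes and all stereocentres as they are.

Step 15
Reactants: 19 methyl 3β,15-bis(tert-butyldimethylsilyloxy)labda-8(17),13E-dien-19-oate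
Product: 20 methyl 3β,15-dihydroxylabda-8(17),13E-dien-19-oate
Conditions: HF·pyridine, pyridine/THF, 0 → 40 °C
Reagents that add atoms: none
Why: buffered fluoride desilylation removes both silyl ethers under conditions too mild to isomerise the exocyclic alkene or to open the β-hydroxy ester by retro-aldol cleavage.

Step 16
Reactants: 20 methyl 3β,15-dihydroxylabda-8(17),13E-dien-19-oate
Product: 21 methyl 3,15-dioxolabda-8(17),13E-dien-19-oate
Conditions: Dess–Martin periodinane (2.5 equiv), CH2Cl2, rt
Reagents that add atoms: none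
Why: Dess–Martin oxidation converts the placeholder C3 alcohol into the ketone (a β-keto ester that cannot epimerise because C4 is quaternary) and the allylic alcohol into the (E)-enal.

Step 17
Reactants: 21 methyl 3,15-dioxolabda-8(17),13E-dien-19-oate
Product: 22 methyl 3α,15-dihydroxylabda-8(17),13E-dien-19-oate
Conditions: LiBH(s-Bu)3 (2.5 equiv), THF, −78 °C; aqueous NH4Cl
Reagents that add atoms: none
Why: the bulky trialkylborohydride should attack the C3 ketone of the trans-fused ring A from the equatorial direction, giving the axial 3α-alcohol, and reduce the β,β-disubstituted enal in the 1,2-sense back to the (E)-allylic alcohol.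

Step 18
Reactants: 22 methyl 3α,15-dihydroxylabda-8(17),13E-dien-19-oate
Product: 23 methyl 3α,15-diacetoxylabda-8(17),13E-dien-19-oate
Conditions: Ac2O, DMAP (cat.), pyridine, 50 °C
Reagents that add atoms: acetic anhydride, CC(=O)OC(C)=O
Why: DMAP-catalysed acetylation esterifies both alcohols, the axial C3 hydroxyl needing the nucleophilic catalyst and gentle warming.

Step 19
Reactants: 23 methyl 3α,15-diacetoxylabda-8(17),13E-dien-19-oate
Product: 24 methyl 3α-acetoxy-15-hydroxylabda-8(17),13E-dien-19-oate (target)
Conditions: K2CO3 (cat.), MeOH, 0 °C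
Reagents that add atoms: none
Why: base-catalysed transesterification should remove the unhindered primary allylic acetate much faster than the axial secondary acetate next to quaternary C4, releasing the target without touching any stereocentre.

**Compound list**

1 | methyl 2,6-dimethoxybenzoate | COC(=O)c1c(OC)cccc1OC | starting material
2 | methyl 2,6-dimethoxy-1-methylcyclohexa-2,5-diene-1-carboxylate (bis-enol ether, not isolated) | COC(=O)C1(C)C(OC)=CCC=C1OC | intermediate
3 | methyl 1-methyl-2,6-dioxocyclohexane-1-carboxylate | COC(=O)C1(C)C(=O)CCCC1=O | intermediate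
4 | methyl (1S,2S)-2-hydroxy-1-methyl-6-oxocyclohexane-1-carboxylate | O=C1CCC[C@H](O)[C@]1(C)C(=O)OC | intermediate
5 | methyl (1S,2S)-2-(tert-butyldimethylsilyloxy)-1-methyl-6-oxocyclohexane-1-carboxylate | O=C1CCC[C@H](O[Si](C)(C)C(C)(C)C)[C@]1(C)C(=O)OC | intermediate
6 | methyl (1S,2S)-2-(tert-butyldimethylsilyloxy)-1,5-dimethyl-6-oxocyclohexane-1-carboxylate (C5 epimers) | O=C1C(C)CC[C@H](O[Si](C)(C)C(C)(C)C)[C@]1(C)C(=O)OC | intermediate
7 | methyl (1S,6S)-6-(tert-butyldimethylsilyloxy)-1,3-dimethyl-2-(trifluoromethylsulfonyloxy)cyclohex-2-ene-1-carboxylate | CC1=C(OS(=O)(=O)C(F)(F)F)[C@@](C)(C(=O)OC)[C@@H](O[Si](C)(C)C(C)(C)C)CC1 | intermediate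
8 | geraniol | CC(C)=CCC/C(C)=C/CO | starting material
9 | tert-butyl[(2E)-3,7-dimethylocta-2,6-dienyloxy]dimethylsilane | CC(C)=CCC/C(C)=C/CO[Si](C)(C)C(C)(C)C | intermediate
10 | tert-butyl{[(2E)-5-[(2R)-3,3-dimethyloxiran-2-yl]-3-methylpent-2-enyl]oxy}dimethylsilane | CC1(C)O[C@@H]1CC/C(C)=C/CO[Si](C)(C)C(C)(C)C | intermediate
11 | (3R,6E)-8-(tert-butyldimethylsilyloxy)-2,6-dimethylocta-1,6-dien-3-ol | C=C(C)[C@H](O)CC/C(C)=C/CO[Si](C)(C)C(C)(C)C | intermediate
12 | tributyl({[(3R,6E)-8-(tert-butyldimethylsilyloxy)-2,6-dimethylocta-1,6-dien-3-yl]oxy}methyl)stannane | C=C(C)[C@H](OC[Sn](CCCC)(CCCC)CCCC)CC/C(C)=C/CO[Si](C)(C)C(C)(C)C | intermediate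
13 | methyl (1R,6S)-6-(tert-butyldimethylsilyloxy)-2-({[(3R,6E)-8-(tert-butyldimethylsilyloxy)-2,6-dimethylocta-1,6-dien-3-yl]oxy}methyl)-1,3-dimethylcyclohex-2-ene-1-carboxylate | CC1=C(CO[C@H](CC/C(C)=C/CO[Si](C)(C)C(C)(C)C)C(C)=C)[C@@](C)(C(=O)OC)[C@@H](O[Si](C)(C)C(C)(C)C)CC1 | intermediate
14 | carboxylic acid of 13 (bis-allylic ether acid) | CC1=C(CO[C@H](CC/C(C)=C/CO[Si](C)(C)C(C)(C)C)C(C)=C)[C@@](C)(C(=O)O)[C@@H](O[Si](C)(C)C(C)(C)C)CC1 | intermediate
15 | (1R,6S)-6-(tert-butyldimethylsilyloxy)-2-[(1S,3E,7E)-9-(tert-butyldimethylsilyloxy)-1-hydroxy-3,7-dimethylnona-3,7-dienyl]-1,3-dimethylcyclohex-2-ene-1-carboxylic acid (dienol acid, formed as its dipotassium salt, not isolated) | CC1=C([C@@H](O)C/C(C)=C/CC/C(C)=C/CO[Si](C)(C)C(C)(C)C)[C@@](C)(C(=O)O)[C@@H](O[Si](C)(C)C(C)(C)C)CC1 | intermediate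
16 | 3β,15-bis(tert-butyldimethylsilyloxy)-6-oxo-6,7-secolabda-7,13E-dien-19-oic acid (aldehyde acid with 5α-H, 10β-methyl and an isopropenyl group on C9, not isolated) | C=C(C)[C@H](CC/C(C)=C/CO[Si](C)(C)C(C)(C)C)[C@@]1(C)CC[C@H](O[Si](C)(C)C(C)(C)C)[C@](C)(C(=O)O)[C@@H]1C=O | intermediate
17 | 3β,15-bis(tert-butyldimethylsilyloxy)-6β-hydroxylabda-8(17),13E-dien-19-oic acid | C=C1C[C@@H](O)[C@@H]2[C@](C)(CC[C@H](O[Si](C)(C)C(C)(C)C)[C@]2(C)C(=O)O)[C@H]1CC/C(C)=C/CO[Si](C)(C)C(C)(C)C | intermediate
18 | methyl 3β,15-bis(tert-butyldimethylsilyloxy)-6β-[(methylsulfanyl)carbonothioyloxy]labda-8(17),13E-dien-19-oate | C=C1C[C@@H](OC(=S)SC)[C@@H]2[C@](C)(CC[C@H](O[Si](C)(C)C(C)(C)C)[C@]2(C)C(=O)OC)[C@H]1CC/C(C)=C/CO[Si](C)(C)C(C)(C)C | intermediate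
19 | methyl 3β,15-bis(tert-butyldimethylsilyloxy)labda-8(17),13E-dien-19-oate | C=C1CC[C@@H]2[C@](C)(CC[C@H](O[Si](C)(C)C(C)(C)C)[C@]2(C)C(=O)OC)[C@H]1CC/C(C)=C/CO[Si](C)(C)C(C)(C)C | intermediate
20 | methyl 3β,15-dihydroxylabda-8(17),13E-dien-19-oate | C=C1CC[C@@H]2[C@](C)(CC[C@H](O)[C@]2(C)C(=O)OC)[C@H]1CC/C(C)=C/CO | intermediate
21 | methyl 3,15-dioxolabda-8(17),13E-dien-19-oate | C=C1CC[C@@H]2[C@](C)(CCC(=O)[C@]2(C)C(=O)OC)[C@H]1CC/C(C)=C/C=O | intermediate
22 | methyl 3α,15-dihydroxylabda-8(17),13E-dien-19-oate | C=C1CC[C@@H]2[C@](C)(CC[C@@H](O)[C@]2(C)C(=O)OC)[C@H]1CC/C(C)=C/CO | intermediate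
23 | methyl 3α,15-diacetoxylabda-8(17),13E-dien-19-oate | C=C1CC[C@@H]2[C@](C)(CC[C@@H](OC(C)=O)[C@]2(C)C(=O)OC)[C@H]1CC/C(C)=C/COC(C)=O | intermediate
24 | methyl 3α-acetoxy-15-hydroxylabda-8(17),13E-dien-19-oate, i.e. methyl (1R,2R,4aR,5S,8aR)-2-acetoxy-5-[(E)-5-hydroxy-3-methylpent-3-enyl]-1,4a-dimethyl-6-methylidenedecahydronaphthalene-1-carboxylate | C=C1CC[C@@H]2[C@](C)(CC[C@@H](OC(C)=O)[C@]2(C)C(=O)OC)[C@H]1CC/C(C)=C/CO | target

**Step count and risks**

Total steps: 19. Longest linear sequence: 15 steps (steps 1–5 and 10–19).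

Steps most likely to fail:

1. Step 12. The cascade may go astray in several ways: deprotonation at C9–H or a [1,2] shift instead of the [2,3] shift, loss of (E) selectivity or of chirality transfer in the first shift, or closure to the cis-fused ring. The fallback sets out from triflate 7 and silyl ether 9 and comes back at 15; it fixes the alkene geometry and the C6 carbinol separately, then runs the two later stages as separate operations. Aminocarbonylation of 7 (Pd(OAc)2 (palladium diacetate), a bisphosphine, CO, MeNHOMe·HCl, Et3N) would give the N-methoxy-N-methylamide F1. Allylic oxidation of 9 (SeO2 cat., t-BuOOH; then NaBH4) would give the (2E,6E)-8-hydroxy compound F2, and MsCl/LiCl the allylic chloride F3. The allylbarium reagent from F3 (activated barium from BaI2 and lithium biphenylide, THF, −78 °C) adds through its unsubstituted end with retention of alkene geometry to F1, giving the β,γ-unsaturated ketone F4. CBS reduction with the (R)-catalyst sets the (S)-carbinol, which lactonises onto the methyl ester to give the dienyl lactone F5. KOH opens F5 to the potassium salt of 15; KH/18-crown-6 then gives 16, and Me2AlCl gives 17.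

2. Step 10. Transfer of the alkoxymethyl group from tin to the hindered tetrasubstituted alkenylpalladium intermediate may be too slow, so that the triflate is reduced or hydrolysed instead. The fallback sets out from 7 and comes back at 13, building the ether by O-alkylation. Reductive carbonylation of 7 (Pd(OAc)2, 1,3-bis(diphenylphosphino)propane, CO, Et3SiH, Et3N) would give the enal F6; Luche reduction (NaBH4, CeCl3·7H2O, MeOH, −78 °C) the allylic alcohol F7; and MsCl/Et3N followed by LiBr the allylic bromide F8. Williamson reaction of F8 with the potassium alkoxide of 11 (KH, THF) then gives 13.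

3. Step 13. The hindered axial 6β-alkoxide may add to CS2 only reversibly and incompletely, or may close onto C19 once the ester is methylated, so that the xanthate is not formed cleanly. The fallback sets out from 17 and comes back at 19; it makes deliberate use of the ring closure and cleaves the lactone at the alkyl–oxygen bond. Acid-catalysed lactonisation (pyridinium p-toluenesulfonate cat., CH2Cl2, rt) would close 17 to the 19,6β-lactone F9. PhSeNa (from (PhSe)2 and NaBH4, DMF, 120 °C) opens the lactone by SN2 attack at C6 with inversion, and MeI esterifies the carboxylate to the 6α-phenylselanyl methyl ester F10. Bu3SnH/AIBN then removes the selenium to give 19.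

**Further compounds**

F1 | step 12 | methyl (1R,6S)-6-(tert-butyldimethylsilyloxy)-2-[methoxy(methyl)carbamoyl]-1,3-dimethylcyclohex-2-ene-1-carboxylate | CC1=C(C(=O)N(C)OC)[C@@](C)(C(=O)OC)[C@@H](O[Si](C)(C)C(C)(C)C)CC1
F2 | step 12 | (2E,6E)-8-(tert-butyldimethylsilyloxy)-2,6-dimethylocta-2,6-dien-1-ol | OC/C(C)=C/CC/C(C)=C/CO[Si](C)(C)C(C)(C)C
F3 | step 12 | tert-butyl{[(2E,6E)-8-chloro-3,7-dimethylocta-2,6-dienyl]oxy}dimethylsilane | ClC/C(C)=C/CC/C(C)=C/CO[Si](C)(C)C(C)(C)C
F4 | step 12 | methyl (1R,6S)-6-(tert-butyldimethylsilyloxy)-2-[(3E,7E)-9-(tert-butyldimethylsilyloxy)-3,7-dimethylnona-3,7-dienoyl]-1,3-dimethylcyclohex-2-ene-1-carboxylate | CC1=C(C(=O)C/C(C)=C/CC/C(C)=C/CO[Si](C)(C)C(C)(C)C)[C@@](C)(C(=O)OC)[C@@H](O[Si](C)(C)C(C)(C)C)CC1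
F5 | step 12 | γ-lactone of 15 (C19 carboxyl closed onto the C6 oxygen, (S) at C6) | CC1=C2[C@H](C/C(C)=C/CC/C(C)=C/CO[Si](C)(C)C(C)(C)C)OC(=O)[C@@]2(C)[C@@H](O[Si](C)(C)C(C)(C)C)CC1
F6 | step 10 | methyl (1R,6S)-6-(tert-butyldimethylsilyloxy)-2-formyl-1,3-dimethylcyclohex-2-ene-1-carboxylate | CC1=C(C=O)[C@@](C)(C(=O)OC)[C@@H](O[Si](C)(C)C(C)(C)C)CC1
F7 | step 10 | methyl (1R,6S)-6-(tert-butyldimethylsilyloxy)-2-(hydroxymethyl)-1,3-dimethylcyclohex-2-ene-1-carboxylate | CC1=C(CO)[C@@](C)(C(=O)OC)[C@@H](O[Si](C)(C)C(C)(C)C)CC1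
F8 | step 10 | methyl (1R,6S)-2-(bromomethyl)-6-(tert-butyldimethylsilyloxy)-1,3-dimethylcyclohex-2-ene-1-carboxylate | CC1=C(CBr)[C@@](C)(C(=O)OC)[C@@H](O[Si](C)(C)C(C)(C)C)CC1
F9 | step 13 | 3β,15-bis(tert-butyldimethylsilyloxy)labda-8(17),13E-dien-19,6β-olide | C=C1C[C@H]2OC(=O)[C@@]3(C)[C@@H](O[Si](C)(C)C(C)(C)C)CC[C@@](C)([C@@H]23)[C@H]1CC/C(C)=C/CO[Si](C)(C)C(C)(C)C
F10 | step 13 | methyl 3β,15-bis(tert-butyldimethylsilyloxy)-6α-(phenylselanyl)labda-8(17),13E-dien-19-oate | C=C1C[C@H]([Se]c2ccccc2)[C@@H]2[C@](C)(CC[C@H](O[Si](C)(C)C(C)(C)C)[C@]2(C)C(=O)OC)[C@H]1CC/C(C)=C/CO[Si](C)(C)C(C)(C)C
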